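The benzene ring is built last. With the cyclopentane numbered C1 (quaternary), C2 (methyl-bearing) and C3 (bromomethylene-bearing), the arene carries C1, the oxygen on the adjacent carbon and a methyl para to C1. This 1,2,4 pattern is isoprene plus a C1-bound alkynylboronate, with boron standing in for oxygen. One cobalt-catalysed [4+2] cycloaddition with DDQ dehydrogenation forms both new arene C–C bonds and the ring, so the crowded aryl–C1 bond is never made by coupling. The precursor is a pinacol alkynylboronate whose cyclopentane already holds both stereocenters and the (E)-bromomethylene, installed while C2 has its favoured configuration, so no enolisable C3 ketone exists once the arene is present.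

Key step: step 6

Assumption: the sense of asymmetric induction in step 2 is set by the choice of antipode of the chiral carbene ligand; the antipode that gives the (R)-configured quaternary carbon is used.
Remark: C1–C5 in the running text are the cyclopentane carbons as defined above; compound names use systematic locants.

Step 1
Reactants: 1 3-ethoxycyclopent-2-en-1-one; 2 ethynyltrimethylsilane
Product: 5 3-[(trimethylsilyl)ethynyl]cyclopent-2-en-1-one, via lithium acetylide 3 (not isolated), via lithium alkoxide 4 (not isolated)
Conditions: 2, n-BuLi, THF, −78 °C; then 1, −78 → 0 °C; 1 M HCl, rt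
Reagents that add atoms: water (from the aqueous HCl; supplies the carbonyl oxygen), SMILES O
Why: 1,2-addition of the lithium acetylide to the vinylogous ester and acid-promoted loss of ethanol and water (Stork–Danheiser transposition) should give the β-alkynyl enone; no stereocenter is formed.

Step 2
Reactants: 5 3-[(trimethylsilyl)ethynyl]cyclopent-2-en-1-one
Product: 7 (2R,3R)-2,3-dimethyl-3-[(trimethylsilyl)ethynyl]cyclopentan-1-one, via magnesium enolate 6 (not isolated)
Conditions: MeMgBr, Cu(OTf)2 (5 mol %), chiral hydroxyalkyl imidazolinium salt (carbene precursor, 6 mol %), Et2O, −30 °C; then MeI, DMPU, −30 °C → rt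
Reagents that add atoms: methylmagnesium bromide, SMILES C[Mg]Br; iodomethane, SMILES CI
Why: Copper-catalysed asymmetric 1,4-addition of a Grignard reagent to a β-alkynyl cyclic enone (with N-heterocyclic carbene ligands such enynones react at the β-carbon and not at the alkyne terminus) should set the quaternary carbon by ligand control of the enone face, and the regiodefined magnesium enolate is then methylated on the face away from the new methyl and next to the slim alkyne, which is also the isomer favoured at equilibrium (tandem conjugate addition–enolate alkylation).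

Step 3
Reactants: 7 (2R,3R)-2,3-dimethyl-3-[(trimethylsilyl)ethynyl]cyclopentan-1-one
Product: 8 {[(1R,2R,3E)-3-(bromomethylidene)-1,2-dimethylcyclopentyl]ethynyl}trimethylsilane
Conditions: [Ph3PCH2Br]Br, NaN(SiMe3)2, THF, −78 °C; then 7, −78 °C → rt
Reagents that add atoms: (bromomethyl)triphenylphosphonium bromide, SMILES BrC[P+](c1ccccc1)(c1ccccc1)c1ccccc1.[Br-]
Why: In this Wittig bromomethylenation the oxaphosphetane should form with bromine turned toward the ring CH2 and away from the methyl-bearing α-carbon, as is usual for α-branched cyclopentanones, giving the E alkene, and the basic ylide cannot erode the α-stereocenter because methyl trans to the neighbouring methyl and cis to the alkyne is the thermodynamically preferred arrangement.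

Step 4
Reactants: 8 {[(1R,2R,3E)-3-(bromomethylidene)-1,2-dimethylcyclopentyl]ethynyl}trimethylsilane
Product: 9 (1R,2R,3E)-3-(bromomethylidene)-1-ethynyl-1,2-dimethylcyclopentane
Conditions: K2CO3, MeOH, rt
Reagents that add atoms: none
Why: Base-catalysed methanolysis (protodesilylation) cleaves only the alkynyl C–Si bond; the alkenyl bromide, which has no hydrogen on the neighbouring sp2 carbon, and both stereocenters are untouched.

Step 5
Reactants: 9 (1R,2R,3E)-3-(bromomethylidene)-1-ethynyl-1,2-dimethylcyclopentane; 10 2-isopropoxy-4,4,5,5-tetramethyl-1,3,2-dioxaborolane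
Product: 13 2-{[(1R,2R,3E)-3-(bromomethylidene)-1,2-dimethylcyclopentyl]ethynyl}-4,4,5,5-tetramethyl-1,3,2-dioxaborolane, via lithium acetylide 11 (not isolated), via lithium borate 12 (not isolated)
Conditions: n-BuLi (1.0 equiv), THF, −78 °C; then 10, −78 °C; HCl in Et2O (1.0 equiv), −78 °C → rt
Reagents that add atoms: none
Why: Deprotonation of the terminal alkyne is much faster than bromine–lithium exchange at a trisubstituted alkenyl bromide at −78 °C, and the acetylide adds to the borate ester to give an ate complex from which anhydrous HCl removes isopropoxide (standard alkynylboronate synthesis from a lithium acetylide); no stereocenter is affected.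

Step 6
Reactants: 13 2-{[(1R,2R,3E)-3-(bromomethylidene)-1,2-dimethylcyclopentyl]ethynyl}-4,4,5,5-tetramethyl-1,3,2-dioxaborolane; 14 isoprene
Product: 16 2-{2-[(1R,2R,3E)-3-(bromomethylidene)-1,2-dimethylcyclopentyl]-5-methylphenyl}-4,4,5,5-tetramethyl-1,3,2-dioxaborolane, via cyclohexa-1,4-diene 15 (not isolated)
Conditions: CoBr2(dppe) (10 mol %), Zn powder (20 mol %), ZnI2 (20 mol %), CH2Cl2, rt; then DDQ, benzene, rt
Reagents that add atoms: none
Why: Zn reduces CoBr2(dppe) to monovalent cobalt, which after halide abstraction by ZnI2 binds isoprene and the alkyne, couples them oxidatively to a trivalent cobaltacycle and releases the six-membered ring by C–C reductive elimination. The closest known reaction type is the cobalt-catalysed [4+2] cycloaddition of alkynylboronic esters with 2-substituted 1,3-dienes followed by DDQ dehydrogenation to arylboronic esters. The one ring formed, the benzene ring, is closed as a cyclohexa-1,4-diene by this metal-mediated formal [4+2] union of a four-carbon and a two-carbon unit (two new C–C bonds), and DDQ then removes a hydride and a proton from the two ring CH2 groups. No stereocenter is created, and the two existing ones are inert because C2 is only allylic and not α to a carbonyl group. The one selectivity needed is regiochemical: quaternary C1 is far bulkier than the planar boronate, so its alkyne carbon should bond to the isoprene CH2 remote from the methyl group, as the substituted carbon of terminal alkynes does with bisphosphine cobalt catalysts, which places methyl para to C1 and meta to boron. The alkenyl bromide is expected to be a spectator, since the metal is held by diene and alkyne and the catalyst is used in a chlorinated solvent.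

Step 7
Reactants: 16 2-{2-[(1R,2R,3E)-3-(bromomethylidene)-1,2-dimethylcyclopentyl]-5-methylphenyl}-4,4,5,5-tetramethyl-1,3,2-dioxaborolane
Product: 17 2-[(1R,2R,3E)-3-(bromomethylidene)-1,2-dimethylcyclopentyl]-5-methylphenol
Conditions: 30% aq. H2O2, NaOH, THF, 0 °C → rt
Reagents that add atoms: hydrogen peroxide, SMILES OO
Why: Hydroperoxide adds to boron and the aryl group migrates from boron to oxygen, so that oxygen arrives exactly at the carbon that carried boron, before the borate ester is hydrolysed (arylboronate oxidation); alkaline peroxide does not attack the electron-poor alkenyl bromide.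

Step 8
Reactants: 17 2-[(1R,2R,3E)-3-(bromomethylidene)-1,2-dimethylcyclopentyl]-5-methylphenol
Product: 18 4-bromo-2-[(1R,2R,3E)-3-(bromomethylidene)-1,2-dimethylcyclopentyl]-5-methylphenol
Conditions: NBS (1.0 equiv), MeCN, 0 °C
Reagents that add atoms: N-bromosuccinimide, SMILES O=C1CCC(=O)N1Br
Why: Electrophilic aromatic bromination should take place para to the hydroxyl group (also ortho to methyl), as with 2-alkyl-5-methylphenols such as thymol, because the only free ortho position lies between OH and CH3 and the bromoalkene is deactivated toward electrophilic bromine.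

Compound list
1 | 3-ethoxycyclopent-2-en-1-one | CCOC1=CC(=O)CC1 | starting material
2 | ethynyltrimethylsilane | C#C[Si](C)(C)C | starting material
3 | lithium (trimethylsilyl)acetylide | [Li]C#C[Si](C)(C)C | intermediate
4 | lithium 3-ethoxy-1-[(trimethylsilyl)ethynyl]cyclopent-2-en-1-olate (racemic) | CCOC1=CC(O[Li])(C#C[Si](C)(C)C)CC1 | intermediate
5 | 3-[(trimethylsilyl)ethynyl]cyclopent-2-en-1-one | C[Si](C)(C)C#CC1=CC(=O)CC1 | intermediate
6 | bromomagnesium (3R)-3-methyl-3-[(trimethylsilyl)ethynyl]cyclopent-1-en-1-olate | C[Si](C)(C)C#C[C@]1(C)CCC(O[Mg]Br)=C1 | intermediate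
7 | (2R,3R)-2,3-dimethyl-3-[(trimethylsilyl)ethynyl]cyclopentan-1-one (ring methyl cis to the alkyne) | C[Si](C)(C)C#C[C@]1(C)CCC(=O)[C@@H]1C | intermediate
8 | {[(1R,2R,3E)-3-(bromomethylidene)-1,2-dimethylcyclopentyl]ethynyl}trimethylsilane | C[Si](C)(C)C#C[C@]1(C)CC/C(=C\Br)[C@@H]1C | intermediate
9 | (1R,2R,3E)-3-(bromomethylidene)-1-ethynyl-1,2-dimethylcyclopentane | C#C[C@]1(C)CC/C(=C\Br)[C@@H]1C | intermediate
10 | 2-isopropoxy-4,4,5,5-tetramethyl-1,3,2-dioxaborolane | CC(C)OB1OC(C)(C)C(C)(C)O1 | starting material
11 | {[(1R,2R,3E)-3-(bromomethylidene)-1,2-dimethylcyclopentyl]ethynyl}lithium | [Li]C#C[C@]1(C)CC/C(=C\Br)[C@@H]1C | intermediate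
12 | lithium {[(1R,2R,3E)-3-(bromomethylidene)-1,2-dimethylcyclopentyl]ethynyl}(isopropoxy)(pinacolato)borate | [Li+].CC(C)O[B-]1(C#C[C@]2(C)CC/C(=C\Br)[C@@H]2C)OC(C)(C)C(C)(C)O1 | intermediate
13 | 2-{[(1R,2R,3E)-3-(bromomethylidene)-1,2-dimethylcyclopentyl]ethynyl}-4,4,5,5-tetramethyl-1,3,2-dioxaborolane | CC1(C)OB(C#C[C@]2(C)CC/C(=C\Br)[C@@H]2C)OC1(C)C | intermediate
14 | isoprene (2-methylbuta-1,3-diene) | C=CC(C)=C | starting material
15 | 2-{2-[(1R,2R,3E)-3-(bromomethylidene)-1,2-dimethylcyclopentyl]-5-methylcyclohexa-1,4-dien-1-yl}-4,4,5,5-tetramethyl-1,3,2-dioxaborolane | CC1=CCC([C@]2(C)CC/C(=C\Br)[C@@H]2C)=C(B2OC(C)(C)C(C)(C)O2)C1 | intermediate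
16 | 2-{2-[(1R,2R,3E)-3-(bromomethylidene)-1,2-dimethylcyclopentyl]-5-methylphenyl}-4,4,5,5-tetramethyl-1,3,2-dioxaborolane | Cc1ccc([C@]2(C)CC/C(=C\Br)[C@@H]2C)c(B2OC(C)(C)C(C)(C)O2)c1 | intermediate
17 | 2-[(1R,2R,3E)-3-(bromomethylidene)-1,2-dimethylcyclopentyl]-5-methylphenol | Cc1ccc([C@]2(C)CC/C(=C\Br)[C@@H]2C)c(O)c1 | intermediate
18 | 4-bromo-2-[(1R,2R,3E)-3-(bromomethylidene)-1,2-dimethylcyclopentyl]-5-methylphenol | Cc1cc(O)c([C@]2(C)CC/C(=C\Br)[C@@H]2C)cc1Br | target

Total step count: 8
Longest linear sequence: 8 steps (1 → 18)

Steps most likely to fail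

Step 6. Three processes may go wrong:
- the oxidative coupling at cobalt may take the opposite orientation, putting methyl meta to C1;
- it may stall at the quaternary propargylic carbon;
- the low-valent metal may insert into the alkenyl C–Br bond.

Fallback: setting out from 13, the cobalt step is replaced by a metal-free pericyclic sequence. Heating 13 with 4-methyl-2H-pyran-2-one (mesitylene, about 170 °C) should give by [4+2] cycloaddition the bridged lactone 7-[(1R,2R,3E)-3-(bromomethylidene)-1,2-dimethylcyclopentyl]-5-methyl-8-(4,4,5,5-tetramethyl-1,3,2-dioxaborolan-2-yl)-2-oxabicyclo[2.2.2]octa-5,7-dien-3-one F1. This loses CO2 by retro-[4+2] under the same conditions and comes back to the route at 16 without a separate oxidation. Orientation then rests on sterics alone: the bulky C1-bearing alkyne carbon is expected to bond to the unsubstituted C6 of the pyrone, so the pyrone methyl again lies para to C1.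

Step 2. The catalyst may discriminate poorly between the faces of the five-membered enone, or methyl may be transferred to the alkyne terminus (1,6-addition) instead of the β-carbon.

Fallback: setting out from 5, the addition–methylation is run with an achiral catalyst (MeMgBr, CuBr·SMe2, Et2O; then MeI, DMPU) to give the racemic ketone rac-(2R,3R)-2,3-dimethyl-3-[(trimethylsilyl)ethynyl]cyclopentan-1-one F2. Acid-catalysed ketalisation with (1R,2R)-1,2-diphenylethane-1,2-diol (pyridinium p-toluenesulfonate, benzene, reflux with azeotropic removal of water) gives two diastereomeric ketals: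
- (2R,3R,6R,7R)-6,7-dimethyl-2,3-diphenyl-7-[(trimethylsilyl)ethynyl]-1,4-dioxaspiro[4.4]nonane F3
- (2R,3R,6S,7S)-6,7-dimethyl-2,3-diphenyl-7-[(trimethylsilyl)ethynyl]-1,4-dioxaspiro[4.4]nonane F4

These are separated by chromatography or crystallisation. Hydrolysis of F3 (aqueous HCl, THF, rt) comes back to the route at 7; its ring-methyl configuration is the stable one and is not at risk under acid.

Step 3. Addition of the thermally fragile halo-ylide to the hindered carbonyl may be slow and lose out to enolisation, or control of the alkene geometry may be insufficient.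

Fallback: setting out from 7, a boron–Wittig olefination is used. LiCH(Bpin)2 is made from bis(4,4,5,5-tetramethyl-1,3,2-dioxaborolan-2-yl)methane and lithium 2,2,6,6-tetramethylpiperidide (THF, 0 °C → rt). This compact, weakly basic nucleophile should give the alkenylboronate 2-{(E)-[(2S,3R)-2,3-dimethyl-3-[(trimethylsilyl)ethynyl]cyclopentylidene]methyl}-4,4,5,5-tetramethyl-1,3,2-dioxaborolane F5, with boron anti to the branched α-carbon. Bromodeboronation with CuBr2 (aqueous MeOH, 60 °C) proceeds with retention of alkene geometry and comes back to the route at 8.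

Further compounds
F1 | step 6 | 7-[(1R,2R,3E)-3-(bromomethylidene)-1,2-dimethylcyclopentyl]-5-methyl-8-(4,4,5,5-tetramethyl-1,3,2-dioxaborolan-2-yl)-2-oxabicyclo[2.2.2]octa-5,7-dien-3-one | O=C1OC2C=C(C)C1C(B3OC(C)(C)C(C)(C)O3)=C2[C@]4(C)CC/C(=C\Br)[C@@H]4C
F2 | step 2 | rac-(2R,3R)-2,3-dimethyl-3-[(trimethylsilyl)ethynyl]cyclopentan-1-one (7 and its enantiomer, 1:1) | C[Si](C)(C)C#C[C@]1(C)CCC(=O)[C@@H]1C.C[Si](C)(C)C#C[C@@]1(C)CCC(=O)[C@H]1C
F3 | step 2 | (2R,3R,6R,7R)-6,7-dimethyl-2,3-diphenyl-7-[(trimethylsilyl)ethynyl]-1,4-dioxaspiro[4.4]nonane | C[Si](C)(C)C#C[C@]1(C)CCC2(O[C@H](c3ccccc3)[C@@H](c3ccccc3)O2)[C@@H]1C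
F4 | step 2 | (2R,3R,6S,7S)-6,7-dimethyl-2,3-diphenyl-7-[(trimethylsilyl)ethynyl]-1,4-dioxaspiro[4.4]nonane | C[Si](C)(C)C#C[C@@]1(C)CCC2(O[C@H](c3ccccc3)[C@@H](c3ccccc3)O2)[C@H]1C
F5 | step 3 | 2-{(E)-[(2S,3R)-2,3-dimethyl-3-[(trimethylsilyl)ethynyl]cyclopentylidene]methyl}-4,4,5,5-tetramethyl-1,3,2-dioxaborolane | C[Si](C)(C)C#C[C@]1(C)CC/C(=C\B2OC(C)(C)C(C)(C)O2)[C@@H]1C
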